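## Structural features

The target is a cembranolide: a 14-membered carbocycle (C1–C14) fused through the C1–C2 bond to an α-methylene γ-butyrolactone (ring O on C2, C15 on C1, C16 carbonyl, exocyclic C15=C17), with the two ring-fusion hydrogens trans. The macrocycle holds three E-trisubstituted alkenes (C3=C4, C7=C8, C11=C12), each with its methyl (C18, C19, C20) on the carbon remote from the neighbouring oxygenated carbon, and two secondary allylic acetates at C6 and C10. There are four stereocentres: the contiguous pair C1 (R) and C2 (S), and the isolated centres C6 (S) and C10 (S). C2/C6 and C6/C10 are 1,5-related across a trisubstituted alkene, out of reach of 1,2- or 1,3-induction. Fragile groups are the methylene lactone (Michael acceptor), the three allylic C–O bonds at C2, C6 and C10 (they can ionise towards a tertiary allyl terminus under acid), and the acetates (they do not survive enolate chemistry). The real difficulty is remote 1,5-stereocontrol combined with E geometry at trisubstituted alkenes, followed by closure of the 14-membered ring without loss of either. The key step exploits the C2–C6 segment: two oxygenated carbons joined by E-C3=C4(C18)–C5H2 in a 1,5-anti relationship. This is a 2-methylpropene unit that can be inserted as a 1,3-diborylated linchpin between a C2 aldehyde and a C6 aldehyde, with the transient boron-bearing C3 centre carrying the stereochemical information from C2 to C6.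

## Logic of the disconnections

39 to 38 to 37: the two acetyl C–O bonds at C6 and C10 are cut first, then the hydroxyls are masked as silyl ethers. Acetates cannot be present when the lactone enolate is formed, so acetylation has to be the last step. The demand is a mild desilylation and acylation that leave the methylene lactone alone.

37 to 34: the C15=C17 bond is cut. The exocyclic methylene is the most reactive group and is therefore added last to a saturated lactone. The forward step needs a lactone enolate in a molecule with no other acidic or acylated site, which is why both hydroxyls of 34 are silyl ethers.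

34 to 33 to 32 to 31 to 30: the C12–C20 bond is cut back to an alkenyl iodide, an alkenylsilane and finally the ring alkyne C11≡C12. A trans-addition across a ring alkyne gives the E-trisubstituted alkene that is otherwise hard to make stereoselectively inside a macrocycle. The forward steps must place the metalloid on C12, remote from the C10 hydroxyl, and exchange it with retention.

30 to 29 to 28: the ring bond C11≡C12 is cut by alkyne metathesis, which opens the macrocycle to an acyclic diyne with two methyl-capped alkynes. The cut lies away from all stereocentres. The forward step needs high dilution and no free hydroxyl, hence the silyl ether on C6 in 28.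

28 to 27 to 26: the C6 silyl ether and the lactone C16–O bond are cut. Closing the lactone from a γ-hydroxy ester consumes the C2 hydroxyl and so tells it apart from the C6 hydroxyl without a protecting-group step. The forward step must cleave a tert-butyl ester without ionising the allylic alcohols.

26 to 8, 24 and 16: the C2–C3 and C5–C6 bonds are cut. This removes the C3–C5 unit with its methyl and reduces the problem to two aldehydes of similar size, each with one stereocentre. The forward step must control the C2 face, the anti C2/C3 relationship, the E geometry of C3=C4 and the relay to C6, and must sort the two aldehydes by order of addition.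

24 to 23 to 22 and 18; 22 to 21 to 19; 18 to 17: the allylic C–B bond of 24 is cut. Hydroboration of an allenylboronate would put hydrogen, not methyl, on C4, so the methyl-bearing reagent must come from an allylmetal and a chloroborane. The allylmetal is traced to an α-chloroallylic boronate and that to an isopropenyl boronate. The chloroborane comes from the pinene.

8 to 7 to 6 to 5 to 2 and 3, and 2 to 1: the C1–C15 bond is cut as an auxiliary-controlled enolate alkylation that sets C1. The aldehyde carbon C2 is the former acyl carbon. The forward sequence must keep the tert-butyl ester through reductive removal of the auxiliary and must not epimerise the α-branched aldehyde.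

16 to 15 to 14 to 13 to 10 and 12, then 10 to 9 and 12 to 11: the C9–C10 bond is cut as a vinylogous aldol. This delivers the C10 carbinol, the E-C7=C8 alkene with its methyl and the C6 carbon at the ester level in one step. The forward step needs γ-selectivity, E geometry and catalyst control of the ynal face.

## Other disconnections considered

Alternative 1: The cut is the C1–C2 bond of the carbocycle, traced back to the 17-membered propargyl allyl ether A1 in which C2 and C17 are joined through oxygen.
- Forward step: a chiral lithium amide removes a propargylic hydrogen at C2 and the anion undergoes a [2,3]-sigmatropic shift through a five-membered envelope. C1–C2 forms, O–C17 breaks, and the ring contracts to the 14-membered A2 with the C2 hydroxyl, the C1 centre and the C15=C17 alkene.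
- In favour: it forms the most congested ring bond and both contiguous stereocentres at once, and it closes the large ring as an ether, which is easier than a C–C closure. The E geometry of the C1=C15 alkene of A1 maps onto the required relative configuration. Ring contractions of this type are established for 14-membered carbocycles, so on precedent it is better than the chosen key step. C17 also arrives without a separate methylenation.
- Against: A2 still lacks the C4 methyl, so C3≡C4 needs a trans-hydrometalation and methylation remote from the C2 hydroxyl. C16 must be oxidised to the carboxyl level in the presence of three other allylic methyl groups. The chiral base must cooperate with the resident C6 and C10 centres, which may be a mismatched case. C6 and C10 have to be set separately during the linear assembly of A1.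
- Comparison: Alternative 1 addresses C1/C2, the chosen plan C2/C6. Mechanistically it is the better-documented step. In step economy the chosen plan should be shorter after the key step, because C16 enters at the right oxidation level with 8 and C2, C6 and E-C3=C4 are formed together.

Alternative 2: The cut removes C16 and the C16–O bond, tracing the lactone back to the macrocyclic homopropargylic alcohol A3 with a trans C2 hydroxyl and a C1 ethynyl group.
- Forward step: PdCl2 (divalent palladium) with PPh3 and SnCl2 under CO would form an alkoxycarbonyl–palladium species at the C2 oxygen, insert the alkyne and protonate, giving A4 with C15–C16, C16–O and the exocyclic methylene in place.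
- In favour: the methylene lactone forms in one step without an enolate, and silyl ethers are untouched. On the lactone end game it is better than the chosen plan, which needs steps 23 to 25 for the same result.
- Against: it is a functional-group finish and builds no ring bond of the macrocycle and no stereocentre. A3 has a propargylic, epimerisable C1 hydrogen. Lewis-acidic tin chloride and palladium hydride species at elevated temperature would meet an allylic C2 hydroxyl and two allylic silyl ethers, so ionisation and alkene isomerisation are risks. The fragment corresponding to 8 would be an α-ethynyl aldehyde, which is configurationally labile, so this finish does not combine well with the chosen fragment union.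
- Comparison: both plans leave macrocyclisation to another step, so they are equal there. Alternative 2 is better in precedent and at the lactone stage. The chosen plan is better in what the key step contributes to the skeleton (two C–C bonds, two stereocentres, one alkene).

Alternative 3: The cut is the C11=C12 alkene, traced back to the ring alkyne of A6 and from there to the diyne lactone A5.
- Forward step: Mo(≡CC6H4OMe-4)(OSiPh3)3 with 5 Å molecular sieves would exchange the two methyl-capped alkynes, close the 14-membered ring and release but-2-yne. A trans-addition across C11≡C12 then leads to the E alkene.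
- In favour: the closure is reliable for rings of this size, lies far from the stereocentres, and tolerates lactone, silyl ethers and alkenes.
- Against: it sets no stereocentre. The alkyne costs three further steps and depends on placing the metalloid on C12, remote from the C10 hydroxyl. It leaves open how A5 acquires C2, C6, C10 and two E alkenes.
- Comparison: this is a complement and not a rival. The chosen plan uses the same closure in step 18 (29 differs from A6 only in the silyl group on C10), so on the ring-closing event the two are equal. A route based on Alternative 3 alone would set C2 and C6 in separate, fully precedented operations, which is better in certainty. The chosen plan sets both and the C3=C4 alkene in one operation, which is better in convergence but rests on an unproven step.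

Key step: step 15

Remarks before the steps:
- Positions are given in cembrane numbering throughout; Ipc is isopinocampheyl derived from (+)-α-pinene.
- Assumption: the (S,S) antipode of the bis-phosphoramide catalyst in step 8 is taken to direct the dienolate to the Si face of 10; if the sense is the reverse, the (R,R) antipode is used.
- The configurations of 8, 16, 24 and 26 were re-derived against the target (C1 R, C2 S, C6 S, C10 S) and agree. The C2 descriptor is R in 26 to 36 only because the CIP ranking of C1 against C3 changes once C15 becomes sp2.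
- Step 20 must put silicon on C12, the alkyne carbon remote from the C10 hydroxyl. This is the regiochemistry of the cationic Cp*Ru catalyst, so that catalyst is specified.

## Steps

Step 1
Reactants: 1 hex-5-ynoic acid
Product: 2 hept-5-ynoic acid
Conditions: n-BuLi (2.2 equiv), THF/DMPU, −78 to 0 °C; MeI; aq. HCl
Reagents that add atoms: iodomethane, CI
Why: The carboxylate–acetylide dianion is alkylated at carbon by MeI while the carboxylate is spared (acetylide alkylation).

Step 2
Reactants: 2 hept-5-ynoic acid; 3 (S)-4-benzyloxazolidin-2-one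
Product: 5 (S)-4-benzyl-3-(hept-5-ynoyl)oxazolidin-2-one, via mixed pivalic anhydride 4 (not isolated)
Conditions: PivCl, Et3N, THF, −20 °C; then 3, LiCl, −20 °C to rt
Reagents that add atoms: none
Why: Mixed-anhydride N-acylation; LiCl and Et3N activate the carbamate NH, so no strong base is needed.

Step 3
Reactants: 5 (S)-4-benzyl-3-(hept-5-ynoyl)oxazolidin-2-one
Product: 6 tert-butyl (R)-3-[(S)-4-benzyl-2-oxooxazolidine-3-carbonyl]oct-6-ynoate
Conditions: NaN(SiMe3)2, THF, −78 °C; BrCH2CO2tBu, −78 to −40 °C
Reagents that add atoms: tert-butyl bromoacetate, BrCC(=O)OC(C)(C)C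
Why: The chelated Z sodium enolate is alkylated on the face opposite the benzyl group (oxazolidinone-auxiliary alkylation), which sets C1 as R.

Step 4
Reactants: 6 tert-butyl (R)-3-[(S)-4-benzyl-2-oxooxazolidine-3-carbonyl]oct-6-ynoate
Product: 7 tert-butyl (R)-3-(hydroxymethyl)oct-6-ynoate
Conditions: LiBH4, MeOH (1.1 equiv), THF, 0 °C
Reagents that add atoms: none
Why: LiBH4 reduces the activated imide carbonyl and leaves the hindered tert-butyl ester (reductive auxiliary cleavage); the auxiliary is recovered.

Step 5
Reactants: 7 tert-butyl (R)-3-(hydroxymethyl)oct-6-ynoate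
Product: 8 tert-butyl (R)-3-formyloct-6-ynoate (aldehyde A)
Conditions: PhI(OAc)2, TEMPO (10 mol %), CH2Cl2, rt; used at once
Reagents that add atoms: none
Why: Oxoammonium oxidation of the primary alcohol under near-neutral conditions avoids epimerisation of the α-stereocentre and over-oxidation.

Step 6
Reactants: 9 but-2-yn-1-ol
Product: 10 but-2-ynal
Conditions: MnO2 (excess), CH2Cl2, rt; filtered, kept as CH2Cl2 solution
Reagents that add atoms: none
Why: MnO2 oxidises the propargylic alcohol selectively; the volatile ynal is not concentrated.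

Step 7
Reactants: 11 methyl 3-methylbut-2-enoate
Product: 12 tert-butyl[(1-methoxy-3-methylbuta-1,3-dien-1-yl)oxy]dimethylsilane
Conditions: LDA, THF, −78 °C; TBSCl, DMPU, −78 °C to rt
Reagents that add atoms: tert-butyldimethylsilyl chloride, CC(C)(C)[Si](C)(C)Cl
Why: Kinetic γ-deprotonation of the ester and O-silylation give the silyl dienolate (silyl ketene acetal formation); its ketene-acetal geometry is of no consequence.

Step 8
Reactants: 10 but-2-ynal; 12 tert-butyl[(1-methoxy-3-methylbuta-1,3-dien-1-yl)oxy]dimethylsilane
Product: 13 methyl (S,E)-5-hydroxy-3-methyloct-2-en-6-ynoate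
Conditions: SiCl4 (1.1 equiv), (S,S)-binaphthyldiamine-derived bis-phosphoramide with (CH2)5 tether (2 mol %), iPr2NEt (10 mol %), CH2Cl2, −78 °C; aq. NaHCO3
Reagents that add atoms: none
Why: Vinylogous Mukaiyama aldol: the phosphoramide-bound trichlorosilyl cation activates the ynal and the dienolate attacks through its γ-carbon in the s-trans conformation, which gives the open-chain E enoate; catalyst control (Si-face attack) sets C10 as S.

Step 9
Reactants: 13 methyl (S,E)-5-hydroxy-3-methyloct-2-en-6-ynoate
Product: 14 methyl (S,E)-5-[(tert-butyldimethylsilyl)oxy]-3-methyloct-2-en-6-ynoate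
Conditions: TBSCl, imidazole, DMF, rt
Reagents that add atoms: tert-butyldimethylsilyl chloride, CC(C)(C)[Si](C)(C)Cl
Why: Standard silylation of the propargylic alcohol, needed before the allylic oxidation and the borane chemistry.

Step 10
Reactants: 14 methyl (S,E)-5-[(tert-butyldimethylsilyl)oxy]-3-methyloct-2-en-6-ynoate
Product: 15 (S,E)-5-[(tert-butyldimethylsilyl)oxy]-3-methyloct-2-en-6-yn-1-ol
Conditions: iBu2AlH (2.2 equiv), CH2Cl2, −78 °C; aq. sodium potassium tartrate
Reagents that add atoms: none
Why: 1,2-Reduction of the enoate to the allylic alcohol; alkyne and silyl ether are inert.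

Step 11
Reactants: 15 (S,E)-5-[(tert-butyldimethylsilyl)oxy]-3-methyloct-2-en-6-yn-1-ol
Product: 16 (S,E)-5-[(tert-butyldimethylsilyl)oxy]-3-methyloct-2-en-6-ynal (enal B)
Conditions: MnO2, CH2Cl2, rt
Reagents that add atoms: none
Why: Allylic oxidation with MnO2 gives the enal with retention of the E geometry.

Step 12
Reactants: 17 (+)-α-pinene
Product: 18 (−)-B-chlorodiisopinocampheylborane
Conditions: BH2Cl·SMe2, Et2O, 0 °C to rt; crystallised
Reagents that add atoms: monochloroborane–dimethyl sulfide, C[S+](C)[BH2-]Cl
Why: Double hydroboration of the pinene from the face remote from the gem-dimethyl bridge gives the dialkylchloroborane; crystallisation is expected to raise its optical purity.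

Step 13
Reactants: 19 isopropenylmagnesium bromide
Product: 21 5,5-dimethyl-2-(prop-1-en-2-yl)-1,3,2-dioxaborinane, via isopropenylboronic acid 20 (not isolated)
Conditions: B(OMe)3, THF, −78 °C to rt; aq. HCl; 2,2-dimethylpropane-1,3-diol, MgSO4, Et2O, rt
Reagents that add atoms: trimethyl borate, COB(OC)OC; 2,2-dimethylpropane-1,3-diol, OCC(C)(C)CO
Why: Grignard addition to the borate, hydrolysis and esterification (boronic ester formation); the six-membered ester is chosen because E-selectivity in step 15 depends on a small ligand on boron.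

Step 14
Reactants: 21 5,5-dimethyl-2-(prop-1-en-2-yl)-1,3,2-dioxaborinane
Product: 22 2-(1-chloro-2-methylprop-2-en-1-yl)-5,5-dimethyl-1,3,2-dioxaborinane (racemic)
Conditions: CH2Cl2, n-BuLi, THF, −100 °C; 21; ZnCl2, −100 °C to rt
Reagents that add atoms: dichloromethane, ClCCl
Why: Matteson homologation: LiCHCl2 adds to boron and ZnCl2 promotes 1,2-migration of the isopropenyl group with loss of chloride, giving the α-chloroallylic boronate.

Step 15
Reactants: 22 2-(1-chloro-2-methylprop-2-en-1-yl)-5,5-dimethyl-1,3,2-dioxaborinane; 18 (−)-B-chlorodiisopinocampheylborane; 8 tert-butyl (R)-3-formyloct-6-ynoate; 16 (S,E)-5-[(tert-butyldimethylsilyl)oxy]-3-methyloct-2-en-6-ynal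
Product: 26 tert-butyl (3R)-3-[(1R,2E,5S,6E,9S)-9-(tert-butyldimethylsilyloxy)-1,5-dihydroxy-3,7-dimethyldodeca-2,6-dien-10-yn-1-yl]oct-6-ynoate, via allylzinc chloride 23 (not isolated), via diborylated allyl reagent 24 (not isolated), via anti boryl adduct 25 (not isolated)
Conditions: Zn dust, LiCl, THF, 0 °C to rt, filtered; 18, Et2O, −78 to 0 °C, zinc salts precipitated with 1,4-dioxane; 8 (limiting), −78 °C; 16 (1.5 equiv), −78 °C to rt; aq. NaHCO3, H2O2, 0 °C
Reagents that add atoms: none
Why: Proposed new method: zinc inserts into the allylic C–Cl bond of 22 to give the boryl-substituted allylzinc 23, which transfers its allyl group to the chloroborane 18 (allyl transfer from an allylmetal to a dialkylboron halide), and 1,3-boratropic shifts should then settle on the E 1,3-diboryl isomer 24 in which the bulky CH2B(Ipc)2 group is trans to the boronate. 24 reacts with 8 at −78 °C through a closed six-membered chair with boron on the carbonyl oxygen and C3 as the γ-carbon, forming C2–C3; the E geometry places the boronate equatorial and gives the anti C2-oxy/C3-boryl adduct 25, and the isopinocampheyl groups select the aldehyde Si face, which is the C2 configuration of the target, reagent control overriding the weak bias of the C1 centre whose two CH2 arms are of similar size. 25 is an α-substituted allylboronate that reacts only on warming: with 16 it passes through a second chair in which the C3 substituent is equatorial, so that C5 bonds to C6, the double bond moves to C3=C4 with E geometry and the C3 configuration is relayed to C6 (S), the 1,5-anti relationship. The closest known reaction type is the one-pot double allylboration of two aldehydes with (E)-γ-boryl allyl(diisopinocampheyl)boranes obtained by hydroboration of an allenylboronate, known without a substituent on the central carbon; that hydroboration cannot deliver the C4 methyl because it places hydrogen on C4, hence the transmetalation entry. No ring is closed. The step needs chemoselection between the aldehydes, anti-selectivity, face selectivity and E-selectivity: the first is secured by the order and temperature of addition with 8 limiting, the second by the E reagent, the third by the Ipc groups, and the fourth by the small neopentyl glycol boronate, whose oxygens do not clash with an equatorial C3 group.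

Step 16
Reactants: 26 tert-butyl (3R)-3-[(1R,2E,5S,6E,9S)-9-(tert-butyldimethylsilyloxy)-1,5-dihydroxy-3,7-dimethyldodeca-2,6-dien-10-yn-1-yl]oct-6-ynoate
Product: 27 (4R,5R)-5-[(1E,4S,5E,8S)-8-(tert-butyldimethylsilyloxy)-4-hydroxy-2,6-dimethylundeca-1,5-dien-9-yn-1-yl]-4-(pent-3-yn-1-yl)dihydrofuran-2(3H)-one
Conditions: camphorsulfonic acid (20 mol %), toluene, rt to 40 °C
Reagents that add atoms: none
Why: Acid-catalysed lactonisation: the C2 hydroxyl is γ to the ester and closes the five-membered lactone with loss of tert-butanol, whereas the C6 hydroxyl cannot reach the ester; the two hydroxyls are thus told apart without a protecting group.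

Step 17
Reactants: 27 (4R,5R)-5-[(1E,4S,5E,8S)-8-(tert-butyldimethylsilyloxy)-4-hydroxy-2,6-dimethylundeca-1,5-dien-9-yn-1-yl]-4-(pent-3-yn-1-yl)dihydrofuran-2(3H)-one
Product: 28 (4R,5R)-5-[(1E,4S,5E,8S)-4,8-bis(tert-butyldimethylsilyloxy)-2,6-dimethylundeca-1,5-dien-9-yn-1-yl]-4-(pent-3-yn-1-yl)dihydrofuran-2(3H)-one
Conditions: TBSCl, imidazole, DMF, rt
Reagents that add atoms: tert-butyldimethylsilyl chloride, CC(C)(C)[Si](C)(C)Cl
Why: Silylation of the remaining C6 hydroxyl so that the alkylidyne catalyst meets no protic group.

Step 18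
Reactants: 28 (4R,5R)-5-[(1E,4S,5E,8S)-4,8-bis(tert-butyldimethylsilyloxy)-2,6-dimethylundeca-1,5-dien-9-yn-1-yl]-4-(pent-3-yn-1-yl)dihydrofuran-2(3H)-one
Product: 29 (1R,2R,3E,6S,7E,10S)-6,10-bis(tert-butyldimethylsilyloxy)-17,20-dinorcembra-3,7-dien-11-yn-16,2-olide
Conditions: Mo(≡CC6H4OMe-4)(OSiPh3)3 (15 mol %), 5 Å MS, toluene (2 mM), rt to 60 °C
Reagents that add atoms: none
Why: Ring-closing alkyne metathesis: the molybdenum alkylidyne exchanges the two methyl-capped alkynes through metallacyclobutadienes and the sieves take up but-2-yne, which drives closure of the 14-membered ring at high dilution; alkenes, lactone and silyl ethers are inert to this catalyst.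

Step 19
Reactants: 29 (1R,2R,3E,6S,7E,10S)-6,10-bis(tert-butyldimethylsilyloxy)-17,20-dinorcembra-3,7-dien-11-yn-16,2-olide
Product: 30 (1R,2R,3E,6S,7E,10S)-6,10-dihydroxy-17,20-dinorcembra-3,7-dien-11-yn-16,2-olide
Conditions: HF·pyridine, pyridine, THF, 0 °C to rt
Reagents that add atoms: none
Why: Fluoride cleavage of both silyl ethers; the free C10 hydroxyl is needed to steer the next step, and the lactone is stable to buffered HF.

Step 20
Reactants: 30 (1R,2R,3E,6S,7E,10S)-6,10-dihydroxy-17,20-dinorcembra-3,7-dien-11-yn-16,2-olide
Product: 31 (1R,2R,3E,6S,7E,10S,11Z)-6,10-dihydroxy-12-(triethylsilyl)-17,20-dinorcembra-3,7,11-trien-16,2-olide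
Conditions: [Cp*Ru(MeCN)3]PF6 (5–10 mol %), Et3SiH (1.3 equiv), CH2Cl2, 0 °C to rt
Reagents that add atoms: triethylsilane, CC[SiH](CC)CC
Why: Ruthenium-catalysed trans-hydrosilylation: with the cationic Cp*Ru catalyst a propargylic alcohol takes up silicon at the alkyne carbon remote from the carbinol, so Si goes to C12 and H to C11, trans to each other, which makes C10 and C13 trans across the new ring alkene.

Step 21
Reactants: 31 (1R,2R,3E,6S,7E,10S,11Z)-6,10-dihydroxy-12-(triethylsilyl)-17,20-dinorcembra-3,7,11-trien-16,2-olide
Product: 32 (1R,2R,3E,6S,7E,10S,11Z)-6,10-dihydroxy-12-iodo-17,20-dinorcembra-3,7,11-trien-16,2-olide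
Conditions: N-iodosuccinimide (1.1 equiv), 2,6-lutidine, (CF3)2CHOH, 0 °C
Reagents that add atoms: N-iodosuccinimide, O=C1CCC(=O)N1I
Why: Ipso-iododesilylation: the β-silyl effect makes the alkenylsilane far more reactive towards iodonium than the other trisubstituted alkenes, and the exchange proceeds with retention of geometry.

Step 22
Reactants: 32 (1R,2R,3E,6S,7E,10S,11Z)-6,10-dihydroxy-12-iodo-17,20-dinorcembra-3,7,11-trien-16,2-olide
Product: 33 (1R,2R,3E,6S,7E,10S,11E)-6,10-dihydroxy-17-norcembra-3,7,11-trien-16,2-olide
Conditions: MeZnCl (5 equiv), Pd(PPh3)4 (10 mol %), THF, rt to 40 °C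
Reagents that add atoms: methylzinc chloride, C[Zn]Cl
Why: Negishi coupling of the alkenyl iodide installs C20 with retention and completes E-C11=C12; the excess organozinc covers the two hydroxyls.

Step 23
Reactants: 33 (1R,2R,3E,6S,7E,10S,11E)-6,10-dihydroxy-17-norcembra-3,7,11-trien-16,2-olide
Product: 34 (1R,2R,3E,6S,7E,10S,11E)-6,10-bis(triethylsilyloxy)-17-norcembra-3,7,11-trien-16,2-olide
Conditions: Et3SiCl, imidazole, CH2Cl2, 0 °C to rt
Reagents that add atoms: chlorotriethylsilane, CC[Si](Cl)(CC)CC
Why: Both hydroxyls are masked so that the lactone enolate can be formed without competing alkoxides; triethylsilyl is chosen because it can be removed under mild conditions at the end.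

Step 24
Reactants: 34 (1R,2R,3E,6S,7E,10S,11E)-6,10-bis(triethylsilyloxy)-17-norcembra-3,7,11-trien-16,2-olide
Product: 37 (1R,2S,3E,6S,7E,10S,11E)-6,10-bis(triethylsilyloxy)cembra-3,7,11,15(17)-tetraen-16,2-olide, via Mannich base 35 (not isolated), via trimethylammonium iodide 36 (not isolated)
Conditions: LDA, THF, −78 °C; CH2=NMe2+ I−, −78 °C to rt; MeI, CH2Cl2/MeOH, rt; aq. NaHCO3, rt
Reagents that add atoms: dimethyl(methylidene)ammonium iodide, C=[N+](C)C.[I-]
Why: α-Methylenation by the Mannich route: the lactone enolate is aminomethylated, the amine is quaternised and the ammonium salt eliminates under mild base to the exocyclic alkene; the new C15 centre of 35 is lost in the elimination.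

Step 25
Reactants: 37 (1R,2S,3E,6S,7E,10S,11E)-6,10-bis(triethylsilyloxy)cembra-3,7,11,15(17)-tetraen-16,2-olide
Product: 38 (1R,2S,3E,6S,7E,10S,11E)-6,10-dihydroxycembra-3,7,11,15(17)-tetraen-16,2-olide
Conditions: HF·pyridine, pyridine, THF, 0 °C
Reagents that add atoms: none
Why: Buffered HF removes the triethylsilyl ethers quickly and offers no nucleophile that could add to the methylene lactone.

Step 26
Reactants: 38 (1R,2S,3E,6S,7E,10S,11E)-6,10-dihydroxycembra-3,7,11,15(17)-tetraen-16,2-olide
Product: 39 (1R,2S,3E,6S,7E,10S,11E)-6,10-diacetoxycembra-3,7,11,15(17)-tetraen-16,2-olide (CID11069750)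
Conditions: Ac2O, pyridine, DMAP (cat.), CH2Cl2, 0 °C to rt
Reagents that add atoms: acetic anhydride, CC(=O)OC(C)=O
Why: DMAP-catalysed acetylation of both secondary allylic alcohols gives the target; no stereocentre is touched.

## Compound list

1 | hex-5-ynoic acid | C#CCCCC(=O)O | starting material
2 | hept-5-ynoic acid | CC#CCCCC(=O)O | intermediate
3 | (S)-4-benzyloxazolidin-2-one | O=C1N[C@@H](Cc2ccccc2)CO1 | starting material
4 | hept-5-ynoic pivalic anhydride | CC#CCCCC(=O)OC(=O)C(C)(C)C | intermediate
5 | (S)-4-benzyl-3-(hept-5-ynoyl)oxazolidin-2-one | CC#CCCCC(=O)N1[C@@H](Cc2ccccc2)COC1=O | intermediate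
6 | tert-butyl (R)-3-[(S)-4-benzyl-2-oxooxazolidine-3-carbonyl]oct-6-ynoate | CC#CCC[C@H](CC(=O)OC(C)(C)C)C(=O)N1[C@@H](Cc2ccccc2)COC1=O | intermediate
7 | tert-butyl (R)-3-(hydroxymethyl)oct-6-ynoate | CC#CCC[C@H](CC(=O)OC(C)(C)C)CO | intermediate
8 | tert-butyl (R)-3-formyloct-6-ynoate (aldehyde A) | CC#CCC[C@H](CC(=O)OC(C)(C)C)C=O | intermediate
9 | but-2-yn-1-ol | CC#CCO | starting material
10 | but-2-ynal | CC#CC=O | intermediate
11 | methyl 3-methylbut-2-enoate | COC(=O)C=C(C)C | starting material
12 | tert-butyl[(1-methoxy-3-methylbuta-1,3-dien-1-yl)oxy]dimethylsilane (ketene-acetal geometry undefined) | C=C(C)C=C(OC)O[Si](C)(C)C(C)(C)C | intermediate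
13 | methyl (S,E)-5-hydroxy-3-methyloct-2-en-6-ynoate | COC(=O)/C=C(\C)C[C@H](O)C#CC | intermediate
14 | methyl (S,E)-5-[(tert-butyldimethylsilyl)oxy]-3-methyloct-2-en-6-ynoate | COC(=O)/C=C(\C)C[C@H](O[Si](C)(C)C(C)(C)C)C#CC | intermediate
15 | (S,E)-5-[(tert-butyldimethylsilyl)oxy]-3-methyloct-2-en-6-yn-1-ol | OC/C=C(\C)C[C@H](O[Si](C)(C)C(C)(C)C)C#CC | intermediate
16 | (S,E)-5-[(tert-butyldimethylsilyl)oxy]-3-methyloct-2-en-6-ynal (enal B) | O=C/C=C(\C)C[C@H](O[Si](C)(C)C(C)(C)C)C#CC | intermediate
17 | (+)-α-pinene | CC1=CC[C@@H]2C[C@H]1C2(C)C | starting material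
18 | (−)-B-chlorodiisopinocampheylborane | ClB([C@@H]1C[C@@H]2C[C@H]([C@H]1C)C2(C)C)[C@@H]1C[C@@H]2C[C@H]([C@H]1C)C2(C)C | intermediate
19 | isopropenylmagnesium bromide | CC(=C)[Mg]Br | starting material
20 | isopropenylboronic acid | CC(=C)B(O)O | intermediate
21 | 5,5-dimethyl-2-(prop-1-en-2-yl)-1,3,2-dioxaborinane | CC(=C)B1OCC(C)(C)CO1 | intermediate
22 | 2-(1-chloro-2-methylprop-2-en-1-yl)-5,5-dimethyl-1,3,2-dioxaborinane (racemic) | C=C(C)C(Cl)B1OCC(C)(C)CO1 | intermediate
23 | [(E)-3-(5,5-dimethyl-1,3,2-dioxaborinan-2-yl)-2-methylallyl]zinc chloride (σ-allyl form drawn) | Cl[Zn]C/C(C)=C/B1OCC(C)(C)CO1 | intermediate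
24 | (E)-[3-(5,5-dimethyl-1,3,2-dioxaborinan-2-yl)-2-methylallyl]bis(isopinocampheyl)borane | C/C(CB([C@@H]1C[C@@H]2C[C@H]([C@H]1C)C2(C)C)[C@@H]1C[C@@H]2C[C@H]([C@H]1C)C2(C)C)=C\B1OCC(C)(C)CO1 | intermediate
25 | tert-butyl (3R)-3-[(1S,2S)-1-(diisopinocampheylboryloxy)-2-(5,5-dimethyl-1,3,2-dioxaborinan-2-yl)-3-methylbut-3-en-1-yl]oct-6-ynoate (C2-oxy/C3-boryl anti) | CC#CCC[C@H](CC(=O)OC(C)(C)C)[C@@H](OB([C@@H]1C[C@@H]2C[C@H]([C@H]1C)C2(C)C)[C@@H]1C[C@@H]2C[C@H]([C@H]1C)C2(C)C)[C@@H](B1OCC(C)(C)CO1)C(C)=C | intermediate
26 | tert-butyl (3R)-3-[(1R,2E,5S,6E,9S)-9-(tert-butyldimethylsilyloxy)-1,5-dihydroxy-3,7-dimethyldodeca-2,6-dien-10-yn-1-yl]oct-6-ynoate | CC#CCC[C@H](CC(=O)OC(C)(C)C)[C@@H](O)/C=C(\C)C[C@H](O)/C=C(\C)C[C@H](O[Si](C)(C)C(C)(C)C)C#CC | intermediate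
27 | (4R,5R)-5-[(1E,4S,5E,8S)-8-(tert-butyldimethylsilyloxy)-4-hydroxy-2,6-dimethylundeca-1,5-dien-9-yn-1-yl]-4-(pent-3-yn-1-yl)dihydrofuran-2(3H)-one | O=C1C[C@@H](CCC#CC)[C@@H](O1)/C=C(\C)C[C@H](O)/C=C(\C)C[C@H](O[Si](C)(C)C(C)(C)C)C#CC | intermediate
28 | (4R,5R)-5-[(1E,4S,5E,8S)-4,8-bis(tert-butyldimethylsilyloxy)-2,6-dimethylundeca-1,5-dien-9-yn-1-yl]-4-(pent-3-yn-1-yl)dihydrofuran-2(3H)-one | O=C1C[C@@H](CCC#CC)[C@@H](O1)/C=C(\C)C[C@H](O[Si](C)(C)C(C)(C)C)/C=C(\C)C[C@H](O[Si](C)(C)C(C)(C)C)C#CC | intermediate
29 | (1R,2R,3E,6S,7E,10S)-6,10-bis(tert-butyldimethylsilyloxy)-17,20-dinorcembra-3,7-dien-11-yn-16,2-olide | C1C(=O)O[C@H]2/C=C(\C)C[C@H](O[Si](C)(C)C(C)(C)C)/C=C(\C)C[C@H](O[Si](C)(C)C(C)(C)C)C#CCC[C@H]12 | intermediate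
30 | (1R,2R,3E,6S,7E,10S)-6,10-dihydroxy-17,20-dinorcembra-3,7-dien-11-yn-16,2-olide | C1C(=O)O[C@H]2/C=C(\C)C[C@H](O)/C=C(\C)C[C@H](O)C#CCC[C@H]12 | intermediate
31 | (1R,2R,3E,6S,7E,10S,11Z)-6,10-dihydroxy-12-(triethylsilyl)-17,20-dinorcembra-3,7,11-trien-16,2-olide | C1C(=O)O[C@H]2/C=C(\C)C[C@H](O)/C=C(\C)C[C@H](O)/C=C(\[Si](CC)(CC)CC)CC[C@H]12 | intermediate
32 | (1R,2R,3E,6S,7E,10S,11Z)-6,10-dihydroxy-12-iodo-17,20-dinorcembra-3,7,11-trien-16,2-olide | C1C(=O)O[C@H]2/C=C(\C)C[C@H](O)/C=C(\C)C[C@H](O)/C=C(\I)CC[C@H]12 | intermediate
33 | (1R,2R,3E,6S,7E,10S,11E)-6,10-dihydroxy-17-norcembra-3,7,11-trien-16,2-olide | C1C(=O)O[C@H]2/C=C(\C)C[C@H](O)/C=C(\C)C[C@H](O)/C=C(\C)CC[C@H]12 | intermediate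
34 | (1R,2R,3E,6S,7E,10S,11E)-6,10-bis(triethylsilyloxy)-17-norcembra-3,7,11-trien-16,2-olide | C1C(=O)O[C@H]2/C=C(\C)C[C@H](O[Si](CC)(CC)CC)/C=C(\C)C[C@H](O[Si](CC)(CC)CC)/C=C(\C)CC[C@H]12 | intermediate
35 | (1R,2R,3E,6S,7E,10S,11E)-17-(dimethylamino)-6,10-bis(triethylsilyloxy)cembra-3,7,11-trien-16,2-olide (C15 epimers) | CN(C)CC1C(=O)O[C@H]2/C=C(\C)C[C@H](O[Si](CC)(CC)CC)/C=C(\C)C[C@H](O[Si](CC)(CC)CC)/C=C(\C)CC[C@H]12 | intermediate
36 | trimethylammonium iodide of 35 (C15 epimers) | C[N+](C)(C)CC1C(=O)O[C@H]2/C=C(\C)C[C@H](O[Si](CC)(CC)CC)/C=C(\C)C[C@H](O[Si](CC)(CC)CC)/C=C(\C)CC[C@H]12.[I-] | intermediate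
37 | (1R,2S,3E,6S,7E,10S,11E)-6,10-bis(triethylsilyloxy)cembra-3,7,11,15(17)-tetraen-16,2-olide | C=C1C(=O)O[C@H]2/C=C(\C)C[C@H](O[Si](CC)(CC)CC)/C=C(\C)C[C@H](O[Si](CC)(CC)CC)/C=C(\C)CC[C@H]12 | intermediate
38 | (1R,2S,3E,6S,7E,10S,11E)-6,10-dihydroxycembra-3,7,11,15(17)-tetraen-16,2-olide | C=C1C(=O)O[C@H]2/C=C(\C)C[C@H](O)/C=C(\C)C[C@H](O)/C=C(\C)CC[C@H]12 | intermediate
39 | (1R,2S,3E,6S,7E,10S,11E)-6,10-diacetoxycembra-3,7,11,15(17)-tetraen-16,2-olide (CID11069750) | C=C1C(=O)O[C@H]2/C=C(\C)C[C@H](OC(C)=O)/C=C(\C)C[C@H](OC(C)=O)/C=C(\C)CC[C@H]12 | target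

## Step count and least certain steps

Total: 26 steps. Longest linear sequence: 17 steps (steps 1–5, then 15–26; the branch through steps 6 and 8–11 is equally long).

Step 15 (key step, proposed new method).
- What may go wrong: incomplete zinc-to-boron allyl transfer, leaving allylzinc that adds to 8 without facial control. Incomplete equilibration of 24 to the E isomer, which erodes the anti relationship. Reaction through the geminal diboryl isomer at the wrong allyl terminus. Loss of rate or of E-selectivity in the second allylboration, because the C4 methyl raises the energy of the chair with the equatorial C3 group.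
- Fallback (known chemistry, from 16 and 8, back at 26): catalytic asymmetric propargylation of 16 with allenylboronic acid pinacol ester under a chiral BINOL-derived phosphoric acid (antipode chosen for the S carbinol) would give the homopropargylic alcohol (4S,5E,8S)-8-[(tert-butyldimethylsilyl)oxy]-6-methylundec-5-ene-1,9-diyn-4-ol F1. Zirconium-catalysed methylalumination of its terminal alkyne (Cp2ZrCl2, AlMe3, then I2) would give the iodoalkene (1E,4S,5E,8S)-8-[(tert-butyldimethylsilyl)oxy]-1-iodo-2,6-dimethylundeca-1,5-dien-9-yn-4-ol F2, with the C4 methyl and the E geometry in place. Nozaki–Hiyama–Kishi coupling of F2 with 8 (CrCl2, NiCl2 cat., chiral sulfonamide ligand to control C2) returns to 26.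

Step 8.
- What may go wrong: poor facial selectivity or slow turnover with the small, volatile ynal; competing α-attack of the dienolate; uncertainty about which catalyst antipode gives the S carbinol.
- Fallback (from 10, back at 14): the known methallylborane, made from (−)-B-methoxydiisopinocampheylborane and 2-methylallylmagnesium chloride, would add to 10 with the same facial sense as in step 15 to give (S)-2-methylhept-1-en-5-yn-4-ol F3. Silylation (TBSCl, imidazole) gives (S)-tert-butyldimethyl[(2-methylhept-1-en-5-yn-4-yl)oxy]silane F4. Ozonolysis of the 1,1-disubstituted alkene (O3, CH2Cl2, −78 °C, then Me2S) gives the methyl ketone (S)-4-[(tert-butyldimethylsilyl)oxy]hept-5-yn-2-one F5. Horner–Wadsworth–Emmons olefination with trimethyl phosphonoacetate gives 14 after removal of the Z isomer.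

Step 16.
- What may go wrong: acid-promoted ionisation of the allylic C2–O or C6–O bond (allylic transposition or elimination) competing with slow acyl substitution at the hindered tert-butyl ester.
- Fallback (from 26, back at 27): anionic lactonisation, in which the C2 alkoxide (NaH or KN(SiMe3)2, THF, 0 °C) attacks the ester and expels tert-butoxide. No acid is present and no new compound is formed on the way.

Step 18.
- What may go wrong: oligomerisation by intermolecular metathesis, or failure to close because the trans lactone and the two E alkenes hold the alkyne termini apart; catalyst deactivation.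
- Fallback (from 26, back at 30): the order of the two ring closures is reversed. Silylation of both hydroxyls (TBSOTf, 2,6-lutidine) gives the tris(silyl ether) of 26 F6. The same molybdenum catalyst closes the more flexible open-chain diyne to the 14-membered cycloalkyne tert-butyl ester F7. HF·pyridine gives the triol ester F8, and acid-catalysed lactonisation as in step 16 gives 30.

Step 20.
- What may go wrong: erosion of regioselectivity, with silicon delivered to C11 as well, if the conformation of the macrocycle overrides the preference of the catalyst.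
- Fallback (from 30, back at 32): tethered delivery. Silylation with (HMe2Si)2NH gives the bis(dimethylsilyl) ether of 30 F9. Intramolecular trans-hydrosilylation of the C10 O–SiMe2H group (KOtBu cat., or the same ruthenium catalyst) can only reach C12 through a five-membered ring and gives the 2,5-dihydro-1,2-oxasilole fused at C10–C12 F10. Iododesilylation with N-iodosuccinimide and aqueous work-up cleaves the ring Si–C bond and the remaining C6 silyl ether to give 32.

Further compounds

F1 | step 15 | (4S,5E,8S)-8-[(tert-butyldimethylsilyl)oxy]-6-methylundec-5-ene-1,9-diyn-4-ol | C#CC[C@H](O)/C=C(\C)C[C@H](O[Si](C)(C)C(C)(C)C)C#CC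
F2 | step 15 | (1E,4S,5E,8S)-8-[(tert-butyldimethylsilyl)oxy]-1-iodo-2,6-dimethylundeca-1,5-dien-9-yn-4-ol | I/C=C(\C)C[C@H](O)/C=C(\C)C[C@H](O[Si](C)(C)C(C)(C)C)C#CC
F3 | step 8 | (S)-2-methylhept-1-en-5-yn-4-ol | C=C(C)C[C@H](O)C#CC
F4 | step 8 | (S)-tert-butyldimethyl[(2-methylhept-1-en-5-yn-4-yl)oxy]silane | C=C(C)C[C@H](O[Si](C)(C)C(C)(C)C)C#CC
F5 | step 8 | (S)-4-[(tert-butyldimethylsilyl)oxy]hept-5-yn-2-one | CC(=O)C[C@H](O[Si](C)(C)C(C)(C)C)C#CC
F0 | step 16 | none | none
F6 | step 18 | tert-butyl (3R)-3-[(1R,2E,5S,6E,9S)-1,5,9-tris(tert-butyldimethylsilyloxy)-3,7-dimethyldodeca-2,6-dien-10-yn-1-yl]oct-6-ynoate | CC#CCC[C@H](CC(=O)OC(C)(C)C)[C@@H](O[Si](C)(C)C(C)(C)C)/C=C(\C)C[C@H](O[Si](C)(C)C(C)(C)C)/C=C(\C)C[C@H](O[Si](C)(C)C(C)(C)C)C#CC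
F7 | step 18 | tert-butyl 2-[(1R,2R,3E,6S,7E,10S)-2,6,10-tris(tert-butyldimethylsilyloxy)-4,8-dimethylcyclotetradeca-3,7-dien-11-yn-1-yl]acetate | C1C[C@H](CC(=O)OC(C)(C)C)[C@@H](O[Si](C)(C)C(C)(C)C)/C=C(\C)C[C@H](O[Si](C)(C)C(C)(C)C)/C=C(\C)C[C@H](O[Si](C)(C)C(C)(C)C)C#C1
F8 | step 18 | tert-butyl 2-[(1R,2R,3E,6S,7E,10S)-2,6,10-trihydroxy-4,8-dimethylcyclotetradeca-3,7-dien-11-yn-1-yl]acetate | C1C[C@H](CC(=O)OC(C)(C)C)[C@@H](O)/C=C(\C)C[C@H](O)/C=C(\C)C[C@H](O)C#C1
F9 | step 20 | (1R,2R,3E,6S,7E,10S)-6,10-bis(dimethylsilyloxy)-17,20-dinorcembra-3,7-dien-11-yn-16,2-olide | C1C(=O)O[C@H]2/C=C(\C)C[C@H](O[SiH](C)C)/C=C(\C)C[C@H](O[SiH](C)C)C#CCC[C@H]12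
F10 | step 20 | 2,2-dimethyl-2,5-dihydro-1,2-oxasilole fused at C10 (C5 of the oxasilole), C11 and C12 (C3 of the oxasilole) of the 17,20-dinorcembra-3,7,11-trien-16,2-olide, with 6-(dimethylsilyloxy) | C1C(=O)O[C@H]2/C=C(\C)C[C@H](O[SiH](C)C)/C=C(\C)C[C@@H]3O[Si](C)(C)C(=C3)CC[C@H]12
A1 | alternative 1 | 17-membered propargyl allyl ether (O between C2 and C17; C3≡C4; E-C1=C15; 6S,10S bis-silyl ether) | O1CC#CC[C@H](O[Si](C)(C)C(C)(C)C)/C=C(\C)C[C@H](O[Si](C)(C)C(C)(C)C)/C=C(\C)CC/C=C(\C)C1
A2 | alternative 1 | 14-membered cycloalkyne with C2 hydroxyl and C1 isopropenyl | O[C@H]1C#CC[C@H](O[Si](C)(C)C(C)(C)C)/C=C(\C)C[C@H](O[Si](C)(C)C(C)(C)C)/C=C(\C)CC[C@@H]1C(C)=C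
A3 | alternative 2 | macrocyclic trans C2-hydroxy C1-ethynyl triene, 6,10-bis(silyl ether) | O[C@H]1/C=C(\C)C[C@H](O[Si](C)(C)C(C)(C)C)/C=C(\C)C[C@H](O[Si](C)(C)C(C)(C)C)/C=C(\C)CC[C@@H]1C#C
A4 | alternative 2 | 6,10-bis(tert-butyldimethylsilyl) ether of the target diol | C=C1C(=O)O[C@H]2/C=C(\C)C[C@H](O[Si](C)(C)C(C)(C)C)/C=C(\C)C[C@H](O[Si](C)(C)C(C)(C)C)/C=C(\C)CC[C@H]12
A5 | alternative 3 | diyne lactone with C6 OTBS and C10 OSiEt3 | O=C1C[C@@H](CCC#CC)[C@@H](O1)/C=C(\C)C[C@H](O[Si](C)(C)C(C)(C)C)/C=C(\C)C[C@H](O[Si](CC)(CC)CC)C#CC
A6 | alternative 3 | 14-membered cycloalkyne trans lactone with C6 OTBS and C10 OSiEt3 | C1C(=O)O[C@H]2/C=C(\C)C[C@H](O[Si](C)(C)C(C)(C)C)/C=C(\C)C[C@H](O[Si](CC)(CC)CC)C#CCC[C@H]12
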